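Ring B is built last. The target is cut at C2'–C3', which leads back to a 2,3-dimethoxycyclobutenone (future C3'–C6') whose ring CH carries a 2-methoxyvinyl arm (C1'=C2'). C1' is already bonded to C2 of the finished 5,6,7,8-tetramethoxychromone (rings A and C). Heating opens the four-membered ring to a dienylketene that closes ring B and enolises in one operation. The step exploits the substitution of ring B. The ketene oxygen becomes the single free hydroxyl at C3', flanked by C2'-OMe and C4'-OMe, and the ring CH becomes C6'-H, so no protecting group is needed. The precursor comes from a Stille coupling of alkenylstannane and 4-chlorocyclobutenone.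

Key step: step 11

Remark 1: ring A of the target holds five oxygen atoms (O1 and four OMe), one more than 1,2,3,4-tetramethoxybenzene, so step 1 adds an oxygen before the acetyl group is introduced.

Remark 2 (assumption): the dehydrobromination in step 6 is taken to give the isomer with OMe cis to Br, as acceptor-substituted enol ethers such as 3-methoxyacrylates do. After two couplings with retention, the vinyl OMe of 20 is therefore cis to the four-membered ring (E by the CIP rules), and this geometry disappears when C2' becomes aromatic.

Step 1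
Reactants: 1 1,2,3,4-tetramethoxybenzene
Product: 4 2,3,4,5-tetramethoxyphenol, via aryllithium 2 (not isolated), via dimethyl arylboronate 3 (not isolated)
Conditions: n-BuLi, TMEDA, THF, 0 °C; B(OMe)3, −78 °C to rt; AcOH, 30% aq. H2O2, 0 °C to rt
Reagents that add atoms: hydrogen peroxide, OO
Why: Directed ortho-lithiation (the two ring hydrogens are equivalent, so only one aryllithium can form), borylation and peroxide oxidation with 1,2-aryl shift from boron to oxygen install the fifth oxygen of ring A, the future O1.

Step 2
Reactants: 4 2,3,4,5-tetramethoxyphenol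
Product: 6 1-(2-hydroxy-3,4,5,6-tetramethoxyphenyl)ethanone, via aryl acetate 5 (not isolated)
Conditions: Ac2O, BF3·OEt2 (promoter), 0 to 70 °C; then H2O, 50 °C
Reagents that add atoms: acetic anhydride, CC(=O)OC(C)=O
Why: One-pot O-acetylation and Lewis-acid Fries rearrangement (Friedel–Crafts acylation) can only deliver the acetyl group to the single free ring position, which is ortho to the hydroxyl, and chelation of the o-hydroxyaryl ketone to boron stops further reaction.

Step 3
Reactants: 6 1-(2-hydroxy-3,4,5,6-tetramethoxyphenyl)ethanone; 7 methyl dimethoxyacetate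
Product: 9 2-(dimethoxymethyl)-5,6,7,8-tetramethoxy-4H-chromen-4-one, via 1,3-diketone 8 (not isolated)
Conditions: NaH, THF, 0 °C to reflux; aq. HCl quench; then p-TsOH (cat.), MeOH, reflux
Reagents that add atoms: none
Why: Crossed Claisen condensation of the phenoxide–enolate of 6 with the non-self-condensing ester 7, then acid-catalysed cyclodehydration of the o-hydroxyaryl 1,3-diketone, is the standard chromone synthesis, and methanol as solvent keeps the acetal in place.

Step 4
Reactants: 9 2-(dimethoxymethyl)-5,6,7,8-tetramethoxy-4H-chromen-4-one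
Product: 10 5,6,7,8-tetramethoxy-4-oxo-4H-chromene-2-carbaldehyde
Conditions: CF3CO2H–H2O (4:1), 40 °C
Reagents that add atoms: water, O
Why: Acid-catalysed acetal hydrolysis with a halide-free acid unmasks the aldehyde and leaves the aryl methyl ethers, the peri 5-OMe included, untouched.

Step 5
Reactants: 10 5,6,7,8-tetramethoxy-4-oxo-4H-chromene-2-carbaldehyde; 11 (methoxymethyl)triphenylphosphonium chloride
Product: 13 5,6,7,8-tetramethoxy-2-(2-methoxyethenyl)-4H-chromen-4-one (E/Z mixture; E isomer drawn), via methoxymethylene ylide 12 (not isolated)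
Conditions: 11, NaN(SiMe3)2, THF, 0 °C; then 10, −78 to 0 °C
Reagents that add atoms: none
Why: Wittig methoxymethylenation: at low temperature the ylide attacks the aldehyde far faster than the vinylogous-ester carbonyl or C2 of the chromone, and the mixture of alkene isomers is acceptable since step 6 resets the geometry.

Step 6
Reactants: 13 5,6,7,8-tetramethoxy-2-(2-methoxyethenyl)-4H-chromen-4-one
Product: 15 2-[(Z)-1-bromo-2-methoxyethenyl]-5,6,7,8-tetramethoxy-4H-chromen-4-one, via vicinal dibromide 14 (not isolated)
Conditions: Br2 (1.0 equiv), CH2Cl2, −78 °C; then Et3N, −78 °C to rt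
Reagents that add atoms: bromine, BrBr
Why: Bromine adds to the enol ether, by far the most electron-rich π bond (ring A has no free position), and base-induced dehydrobromination (loss of the acidified C1'-H and of the labile α-alkoxy bromide by an E1cB-like pathway) erases the geometry of 13 and should settle, as with 3-methoxyacrylates, on the isomer with OMe anti to the acceptor ring and cis to Br.

Step 7
Reactants: 15 2-[(Z)-1-bromo-2-methoxyethenyl]-5,6,7,8-tetramethoxy-4H-chromen-4-one
Product: 16 5,6,7,8-tetramethoxy-2-[(Z)-2-methoxy-1-(trimethylstannyl)ethenyl]-4H-chromen-4-one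
Conditions: Me3SnSnMe3, Pd(PPh3)4 (5 mol %), toluene, 90 °C
Reagents that add atoms: hexamethylditin, C[Sn](C)(C)[Sn](C)(C)C
Why: Palladium-catalysed stannylation of an alkenyl bromide with a distannane (oxidative addition, Sn–Sn transmetalation, reductive elimination) replaces Br by SnMe3 with retention of geometry and avoids organolithium reagents, which the chromone would not survive.

Step 8
Reactants: 17 dimethyl squarate
Product: 18 4-hydroxy-2,3-dimethoxycyclobut-2-en-1-one (racemic)
Conditions: LiAlH(OtBu)3, THF, −78 to −20 °C; H2O
Reagents that add atoms: none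
Why: 1,2-Reduction of one of the two equivalent carbonyl groups by a bulky, mild aluminium hydride stops at the 4-hydroxycyclobutenone because the remaining carbonyl is a deactivated vinylogous ester; the new carbinol centre is racemic and is lost later.

Step 9
Reactants: 18 4-hydroxy-2,3-dimethoxycyclobut-2-en-1-one
Product: 19 4-chloro-2,3-dimethoxycyclobut-2-en-1-one (racemic)
Conditions: PPh3 and N-chlorosuccinimide (premixed), CH2Cl2, −20 °C to rt; used promptly
Reagents that add atoms: N-chlorosuccinimide, O=C1CCC(=O)N1Cl
Why: Appel-type chlorination under neutral conditions (alkoxyphosphonium salt, SN2 displacement by chloride at the allylic α-keto carbon) avoids the acid-induced ionisation that would expel a methyl group and lead to the ring dione; the centre stays racemic.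

Step 10
Reactants: 16 5,6,7,8-tetramethoxy-2-[(Z)-2-methoxy-1-(trimethylstannyl)ethenyl]-4H-chromen-4-one; 19 4-chloro-2,3-dimethoxycyclobut-2-en-1-one
Product: 20 4-[(E)-2-methoxy-1-(5,6,7,8-tetramethoxy-4-oxo-4H-chromen-2-yl)ethenyl]-2,3-dimethoxycyclobut-2-en-1-one (racemic at the ring CH; vinyl OMe cis to the four-membered ring)
Conditions: Pd2(dba)3 (2.5 mol %), P(2-furyl)3 (10 mol %), CuI (10 mol %), NMP–THF, 25 to 40 °C
Reagents that add atoms: none
Why: Stille coupling of a 4-chlorocyclobutenone: zerovalent palladium ionises the allylic α-keto C–Cl bond, the alkenyl group passes from tin to palladium with retention (CuI and the weakly donating furylphosphine speed up this slow step for the 1,1-disubstituted stannane), and the C–C bond forms at the CH terminus, which is less hindered than C(OMe) and keeps the vinylogous ester; the ring CH is racemic and vanishes in step 11, and the temperature stays below that of ring opening.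

Step 11
Reactants: 20 4-[(E)-2-methoxy-1-(5,6,7,8-tetramethoxy-4-oxo-4H-chromen-2-yl)ethenyl]-2,3-dimethoxycyclobut-2-en-1-one
Product: 23 agehoustin C, via dienylketene 21 (not isolated), via cyclohexadienone 22 (not isolated)
Conditions: toluene (0.01 M, degassed), 110 °C
Reagents that add atoms: none
Why: Thermal conrotatory 4π electrocyclic opening breaks the strained C3'–C6' bond of 20 reversibly; rotation of the alkenyl arm toward the carbonyl gives dienylketene 21, whereas the isomer from outward rotation can only re-close, so the equilibrium drains through 21. Ring B (six-membered, carbocyclic) is closed by a 6π electrocyclisation that joins the sp ketene carbon C3' to the methoxy-bearing vinyl terminus C2', and dienone 22 then enolises irreversibly by loss of the C2' hydrogen to the aromatic phenol. The closest known reaction type is the thermal rearrangement of 4-alkenylcyclobutenones to phenols, which ends the Danheiser benzannulation and follows Stille couplings of 4-chlorocyclobutenones. No stereocentre is created in the product: the racemic ring CH of 20 becomes C6'-H, and the transient C2' centre of 22 and the alkene geometry vanish on aromatisation. The selectivity required is positional, one hydroxyl against seven methoxy groups, and the connectivity of 20 secures it, since only the former cyclobutenone carbonyl oxygen can end as OH (C3'), each methoxy group travels with its carbon, and the chromone C2=C3 bond is cross-conjugated and cannot join the 6π array. The vinyl methoxy group that faces the ketene should be tolerated because the ketene carbon has no substituent pointing into the gap, in line with the easy thermal re-closure of the terminally disubstituted dienylketenes of the Barton–Quinkert reaction; high dilution suppresses bimolecular ketene capture.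

Compound list
1 | 1,2,3,4-tetramethoxybenzene | COc1ccc(OC)c(OC)c1OC | starting material
2 | (2,3,4,5-tetramethoxyphenyl)lithium | [Li]c1cc(OC)c(OC)c(OC)c1OC | intermediate
3 | dimethyl (2,3,4,5-tetramethoxyphenyl)boronate | COB(OC)c1cc(OC)c(OC)c(OC)c1OC | intermediate
4 | 2,3,4,5-tetramethoxyphenol | COc1cc(O)c(OC)c(OC)c1OC | intermediate
5 | 2,3,4,5-tetramethoxyphenyl acetate | CC(=O)Oc1cc(OC)c(OC)c(OC)c1OC | intermediate
6 | 1-(2-hydroxy-3,4,5,6-tetramethoxyphenyl)ethanone | CC(=O)c1c(O)c(OC)c(OC)c(OC)c1OC | intermediate
7 | methyl dimethoxyacetate | COC(OC)C(=O)OC | starting material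
8 | 1-(2-hydroxy-3,4,5,6-tetramethoxyphenyl)-4,4-dimethoxybutane-1,3-dione | COC(OC)C(=O)CC(=O)c1c(O)c(OC)c(OC)c(OC)c1OC | intermediate
9 | 2-(dimethoxymethyl)-5,6,7,8-tetramethoxy-4H-chromen-4-one | COC(OC)c1cc(=O)c2c(OC)c(OC)c(OC)c(OC)c2o1 | intermediate
10 | 5,6,7,8-tetramethoxy-4-oxo-4H-chromene-2-carbaldehyde | O=Cc1cc(=O)c2c(OC)c(OC)c(OC)c(OC)c2o1 | intermediate
11 | (methoxymethyl)triphenylphosphonium chloride | COC[P+](c1ccccc1)(c1ccccc1)c1ccccc1.[Cl-] | starting material
12 | (methoxymethylidene)triphenylphosphorane | COC=P(c1ccccc1)(c1ccccc1)c1ccccc1 | intermediate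
13 | 5,6,7,8-tetramethoxy-2-(2-methoxyethenyl)-4H-chromen-4-one (E/Z mixture, E isomer drawn) | CO/C=C/c1cc(=O)c2c(OC)c(OC)c(OC)c(OC)c2o1 | intermediate
14 | 2-(1,2-dibromo-2-methoxyethyl)-5,6,7,8-tetramethoxy-4H-chromen-4-one (mixture of diastereomers) | COC(Br)C(Br)c1cc(=O)c2c(OC)c(OC)c(OC)c(OC)c2o1 | intermediate
15 | 2-[(Z)-1-bromo-2-methoxyethenyl]-5,6,7,8-tetramethoxy-4H-chromen-4-one (OMe cis to Br) | CO/C=C(\Br)c1cc(=O)c2c(OC)c(OC)c(OC)c(OC)c2o1 | intermediate
16 | 5,6,7,8-tetramethoxy-2-[(Z)-2-methoxy-1-(trimethylstannyl)ethenyl]-4H-chromen-4-one (OMe cis to Sn) | CO/C=C(\[Sn](C)(C)C)c1cc(=O)c2c(OC)c(OC)c(OC)c(OC)c2o1 | intermediate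
17 | dimethyl squarate | COC1=C(OC)C(=O)C1=O | starting material
18 | 4-hydroxy-2,3-dimethoxycyclobut-2-en-1-one (racemic) | COC1=C(OC)C(=O)C1O | intermediate
19 | 4-chloro-2,3-dimethoxycyclobut-2-en-1-one (racemic) | COC1=C(OC)C(=O)C1Cl | intermediate
20 | 4-[(E)-2-methoxy-1-(5,6,7,8-tetramethoxy-4-oxo-4H-chromen-2-yl)ethenyl]-2,3-dimethoxycyclobut-2-en-1-one (racemic at the ring CH) | CO/C=C(/c1cc(=O)c2c(OC)c(OC)c(OC)c(OC)c2o1)C1C(OC)=C(OC)C1=O | intermediate
21 | (3E,5E)-2,3,6-trimethoxy-5-(5,6,7,8-tetramethoxy-4-oxo-4H-chromen-2-yl)hexa-1,3,5-trien-1-one (ketene and alkenyl arm cis across C5'=C6') | O=C=C(OC)/C(OC)=C\C(=C/OC)c1cc(=O)c2c(OC)c(OC)c(OC)c(OC)c2o1 | intermediate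
22 | 2,3,6-trimethoxy-5-(5,6,7,8-tetramethoxy-4-oxo-4H-chromen-2-yl)cyclohexa-2,4-dien-1-one (racemic at C6, the future C2') | COC1C(=O)C(OC)=C(OC)C=C1c1cc(=O)c2c(OC)c(OC)c(OC)c(OC)c2o1 | intermediate
23 | agehoustin C, 2-(3-hydroxy-2,4,5-trimethoxyphenyl)-5,6,7,8-tetramethoxy-4H-chromen-4-one | COc1cc(-c2cc(=O)c3c(OC)c(OC)c(OC)c(OC)c3o2)c(OC)c(O)c1OC | target

Total step count: 11. Longest linear sequence: 9 (steps 1 to 7, 10 and 11). The squarate branch (steps 8 and 9) joins at step 10.

Steps most likely to fail

Step 11. Inward rotation of the bulky arm is the slower mode of ring opening, and the methoxy group on C2' points into the closing gap. Ring closure may therefore lag behind bimolecular consumption of the ketene, either by dimerisation or by acylation of phenol already formed.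
- The fallback inverts the alkene geometry before the coupling. It sets out from 16 and comes back to the route at 22, and so at 23.
- Triplet-sensitised photoisomerisation of 16 (thioxanthen-9-one, 405 nm, MeCN, rt) should give a photostationary mixture. From it 5,6,7,8-tetramethoxy-2-[(E)-2-methoxy-1-(trimethylstannyl)ethenyl]-4H-chromen-4-one F1 is separated, and recovered 16 is recycled.
- Coupling of F1 with 19 under the conditions of step 10 gives 4-[(Z)-2-methoxy-1-(5,6,7,8-tetramethoxy-4-oxo-4H-chromen-2-yl)ethenyl]-2,3-dimethoxycyclobut-2-en-1-one F2, whose vinyl methoxy group is trans to the four-membered ring.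
- On heating, F2 opens to the (3E,5Z)-dienylketene F3, which presents only hydrogen on the inner face of C2' and closes to 22.

Step 10. Transfer of the hindered, acceptor-bearing 1,1-disubstituted alkenyl group from tin to palladium may be too slow. The oxocyclobutenyl–palladium species could then decay, or protodestannylation could take over.
- The fallback changes the organometallic partner. It sets out from 15, skips step 7 and comes back at 20.
- Insertion of highly active zinc powder (from ZnCl2 and lithium naphthalenide, THF, rt) into the C–Br bond gives bromo[(Z)-2-methoxy-1-(5,6,7,8-tetramethoxy-4-oxo-4H-chromen-2-yl)ethenyl]zinc F4, stabilised by the cis methoxy group.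
- F4 is joined to 19 by Negishi coupling (Pd2(dba)3, P(2-furyl)3, THF, 0 °C to rt), where transmetalation is much faster than from tin.

Step 9. Allylic ionisation of the activated alcohol or of the chloride, followed by chloride attack at the methoxy-bearing terminus and demethylation, may consume the material during formation or isolation.
- The fallback avoids the halide altogether. It sets out from 18 and comes back at 20.
- Acylation of 18 (methyl chloroformate, pyridine, CH2Cl2, 0 °C) gives 2,3-dimethoxy-4-oxocyclobut-2-en-1-yl methyl carbonate F5.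
- Zerovalent palladium (Pd2(dba)3, P(2-furyl)3, DMF, rt) ionises F5 in the Tsuji–Trost manner with loss of carbon dioxide. The methoxide released binds tin and drives transfer of the alkenyl group of 16.
- Any methoxide exchange on the ring is degenerate.

Further compounds
F1 | step 11 | 5,6,7,8-tetramethoxy-2-[(E)-2-methoxy-1-(trimethylstannyl)ethenyl]-4H-chromen-4-one | CO/C=C(/[Sn](C)(C)C)c1cc(=O)c2c(OC)c(OC)c(OC)c(OC)c2o1
F2 | step 11 | 4-[(Z)-2-methoxy-1-(5,6,7,8-tetramethoxy-4-oxo-4H-chromen-2-yl)ethenyl]-2,3-dimethoxycyclobut-2-en-1-one (racemic at the ring CH) | CO/C=C(\c1cc(=O)c2c(OC)c(OC)c(OC)c(OC)c2o1)C1C(OC)=C(OC)C1=O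
F3 | step 11 | (3E,5Z)-2,3,6-trimethoxy-5-(5,6,7,8-tetramethoxy-4-oxo-4H-chromen-2-yl)hexa-1,3,5-trien-1-one | O=C=C(OC)/C(OC)=C\C(=C\OC)c1cc(=O)c2c(OC)c(OC)c(OC)c(OC)c2o1
F4 | step 10 | bromo[(Z)-2-methoxy-1-(5,6,7,8-tetramethoxy-4-oxo-4H-chromen-2-yl)ethenyl]zinc | CO/C=C(\[Zn]Br)c1cc(=O)c2c(OC)c(OC)c(OC)c(OC)c2o1
F5 | step 9 | 2,3-dimethoxy-4-oxocyclobut-2-en-1-yl methyl carbonate (racemic) | COC(=O)OC1C(OC)=C(OC)C1=O
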